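**Plan**

- Numbering: benzofuran O1, C2 (carries syringyl ring A), C3 (carries C9H2OH), benzo ring B (C5 side chain, C7 OMe).
- Retrosynthesis: the allylic alcohol goes back to the acrylate ester, and its C=C (Wittig) to a C5 aldehyde. C3–C9 and O1–C2 are then cut together, leaving formaldehyde and a flat 2-hydroxystilbene. The aryl–vinyl bond of the stilbene (Heck) is cut last, to 5-iodovanillin and 4-vinylsyringol.
- Enabling feature: C2 is benzylic to ring A and para to its free hydroxyl, so it can hold positive charge as a para-quinone methide. O1 of ring B sits at five-ring distance from C2, C9 is a lone one-carbon unit on C3, and every position ortho or para to either hydroxyl is substituted.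
- Forward: sinapic acid is decarboxylated, the styrene is joined to ring B by Heck coupling, and the dihydrofuran (the only ring made) closes in the Prins/phenol-capture step. Ring B keeps its side chain as a formyl group through that step, so that O1 is a poor donor and C3, not C2, is the nucleophilic alkene carbon. Wittig extension and ester reduction finish the chain.
- Stereochemistry: C3 comes from the chiral confined acid in the C3–C9 bond formation. C2 settles trans to C9 through reversible O1–C2 ionisation. Both E alkenes come from Heck and Wittig selectivity.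

Key step: step 3

Assumption: the sense of induction of the imidodiphosphorimidate acid (IDPi: N-triflyl imidodiphosphorimidate built from two 3,3'-diaryl-BINOL units) cannot be predicted for this substrate class, so both antipodes are screened and the one that gives (3S) is used.

Step 1
Reactants: 1 sinapic acid
Product: 2 4-vinylsyringol (4-ethenyl-2,6-dimethoxyphenol)
Conditions: DBU (0.2 equiv), DMF, 130 °C, N2
Reagents that add atoms: none
Why: Thermal decarboxylation of a 4-hydroxycinnamic acid, whose quinone methide tautomer is a vinylogous beta-keto acid and loses CO2 to give the 4-vinylphenol.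

Step 2
Reactants: 2 4-vinylsyringol; 3 5-iodovanillin
Product: 4 (E)-4-hydroxy-3-[2-(4-hydroxy-3,5-dimethoxyphenyl)ethenyl]-5-methoxybenzaldehyde
Conditions: Pd(OAc)2 (5 mol%), P(o-tol)3 (10 mol%), Et3N, DMF, 90 °C, N2
Reagents that add atoms: none
Why: Mizoroki–Heck reaction in which zerovalent palladium formed from Pd(OAc)2 inserts into the C–I bond of 3, the aryl group adds to the unsubstituted terminus of styrene 2 and syn beta-hydride elimination gives the E stilbene, a coupling that is well known for unprotected iodophenols and vinylphenols.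

Step 3
Reactants: 4 (E)-4-hydroxy-3-[2-(4-hydroxy-3,5-dimethoxyphenyl)ethenyl]-5-methoxybenzaldehyde; 5 formaldehyde (as paraformaldehyde)
Product: 7 (2R,3S)-2-(4-hydroxy-3,5-dimethoxyphenyl)-3-(hydroxymethyl)-7-methoxy-2,3-dihydro-1-benzofuran-5-carbaldehyde, via ring A para-quinone methide 6 (not isolated)
Conditions: IDPi (5 mol%, the enantiomer selected for 3S), (CH2O)n (1.2 equiv), CHCl3, −20 °C; then MeOH, aq. NaHCO3
Reagents that add atoms: none
Why: Proposed new method: the confined acid delivers O-protonated monomeric formaldehyde to C3 of stilbene 4, the carbon made nucleophilic by the para hydroxyl of ring A (a vinylogous enol), so that C3–C9 forms and the charge lands on C2 as the O-protonated para-quinone methide 6; the closest known reaction type is the catalytic asymmetric intermolecular Prins reaction of styrenes with paraformaldehyde under IDPi acids, which has not been shown on 1,2-diarylalkenes or with interception by a phenol. The dihydrofuran ring closes by 5-exo-trig attack of the ring B oxygen O1 on C2 of 6, an intramolecular capture that should outrun addition of a second formaldehyde (the path to the usual 1,3-dioxane), the more so as formaldehyde is held near one equivalent. C3 is fixed in the irreversible C–C bond formation by the chiral pocket of the catalyst, which should leave one face of the E alkene open at C3. C2 is fixed relative to C3 under thermodynamic control, because the para-hydroxybenzyl aryl ether bond O1–C2 re-ionises under the acid and settles with ring A trans to C9. The step needs C3 and not C2 as the nucleophilic carbon and needs formaldehyde to react at the alkene and not at O1 or an arene: the formyl group para to O1 makes ring B a vanillin-type, weakly donating phenol that neither stabilises charge at C3 nor readily forms an aryloxymethyl cation, and all positions ortho and para to the two hydroxyls are substituted.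

Step 4
Reactants: 7 (2R,3S)-2-(4-hydroxy-3,5-dimethoxyphenyl)-3-(hydroxymethyl)-7-methoxy-2,3-dihydro-1-benzofuran-5-carbaldehyde; 8 methyl (triphenylphosphoranylidene)acetate
Product: 9 methyl (E)-3-[(2R,3S)-2-(4-hydroxy-3,5-dimethoxyphenyl)-3-(hydroxymethyl)-7-methoxy-2,3-dihydro-1-benzofuran-5-yl]prop-2-enoate
Conditions: toluene, 80 °C
Reagents that add atoms: none
Why: Wittig olefination with a stabilised ylide, which is E-selective with aromatic aldehydes and, being only weakly basic, should leave the free phenol, the primary alcohol and both stereocentres untouched.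

Step 5
Reactants: 9 methyl (E)-3-[(2R,3S)-2-(4-hydroxy-3,5-dimethoxyphenyl)-3-(hydroxymethyl)-7-methoxy-2,3-dihydro-1-benzofuran-5-yl]prop-2-enoate
Product: 11 (E)-3-[(2R,3S)-2-(4-hydroxy-3,5-dimethoxyphenyl)-3-(hydroxymethyl)-7-methoxy-2,3-dihydro-1-benzofuran-5-yl]prop-2-en-1-ol (the target), via enal 10 (not isolated)
Conditions: i-Bu2AlH (6 equiv), THF/toluene, −78 to 0 °C; aq. KNaC4H4O6 work-up
Reagents that add atoms: none
Why: Ester reduction with excess i-Bu2AlH, in which the first equivalents are consumed by the phenol and the primary alcohol and the cinnamate is then reduced 1,2 through enal 10 to the allylic alcohol, as is routine for free-phenolic hydroxycinnamate esters, while neither stereocentre carries an acidic hydrogen.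

**Compound list**

1 | sinapic acid, (E)-3-(4-hydroxy-3,5-dimethoxyphenyl)prop-2-enoic acid | COc1cc(/C=C/C(=O)O)cc(OC)c1O | starting material
2 | 4-vinylsyringol, 4-ethenyl-2,6-dimethoxyphenol | C=Cc1cc(OC)c(O)c(OC)c1 | intermediate
3 | 5-iodovanillin, 4-hydroxy-3-iodo-5-methoxybenzaldehyde | COc1cc(C=O)cc(I)c1O | starting material
4 | (E)-4-hydroxy-3-[2-(4-hydroxy-3,5-dimethoxyphenyl)ethenyl]-5-methoxybenzaldehyde | O=Cc1cc(OC)c(O)c(/C=C/c2cc(OC)c(O)c(OC)c2)c1 | intermediate
5 | formaldehyde (used as paraformaldehyde) | C=O | starting material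
6 | ring A para-quinone methide, (S)-3-[1-(3,5-dimethoxy-4-oxocyclohexa-2,5-dien-1-ylidene)-3-hydroxypropan-2-yl]-4-hydroxy-5-methoxybenzaldehyde, present as its O-protonated ion pair with the catalyst anion | O=Cc1cc(OC)c(O)c(c1)[C@H](C=C1C=C(OC)C(=O)C(OC)=C1)CO | intermediate (not isolated)
7 | (2R,3S)-2-(4-hydroxy-3,5-dimethoxyphenyl)-3-(hydroxymethyl)-7-methoxy-2,3-dihydro-1-benzofuran-5-carbaldehyde (trans) | COc1cc([C@@H]2Oc3c(OC)cc(C=O)cc3[C@H]2CO)cc(OC)c1O | intermediate
8 | methyl (triphenylphosphoranylidene)acetate | COC(=O)C=P(c1ccccc1)(c1ccccc1)c1ccccc1 | starting material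
9 | methyl (E)-3-[(2R,3S)-2-(4-hydroxy-3,5-dimethoxyphenyl)-3-(hydroxymethyl)-7-methoxy-2,3-dihydro-1-benzofuran-5-yl]prop-2-enoate | COc1cc([C@@H]2Oc3c(OC)cc(/C=C/C(=O)OC)cc3[C@H]2CO)cc(OC)c1O | intermediate
10 | (E)-3-[(2R,3S)-2-(4-hydroxy-3,5-dimethoxyphenyl)-3-(hydroxymethyl)-7-methoxy-2,3-dihydro-1-benzofuran-5-yl]prop-2-enal | COc1cc([C@@H]2Oc3c(OC)cc(/C=C/C=O)cc3[C@H]2CO)cc(OC)c1O | intermediate (not isolated)
11 | (E)-3-[(2R,3S)-2-(4-hydroxy-3,5-dimethoxyphenyl)-3-(hydroxymethyl)-7-methoxy-2,3-dihydro-1-benzofuran-5-yl]prop-2-en-1-ol | COc1cc([C@@H]2Oc3c(OC)cc(/C=C/CO)cc3[C@H]2CO)cc(OC)c1O | target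

**Step count**

Total: 5 steps. Longest linear sequence: 5 steps (sinapic acid 1 to target 11); 5-iodovanillin 3 enters at step 2.

**Steps most likely to fail**

Step 3 (the proposed new method).
- What may go wrong: formaldehyde may add at C2 instead of C3, or the catalyst pocket may fail to tell the two faces at C3 apart.
- Protonation of the electron-rich alkene (ring closure without C9, or cationic oligomerisation) may outrun the Prins addition.
- The methoxy-activated positions of ring A may be hydroxymethylated, or a second formaldehyde may divert material to a 1,3-dioxane.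
- Fallback with known chemistry: the C2–C3 bond is made by enantioselective carbenoid C–H insertion. It sets out from 3 and comes back to the route at 11. Wittig olefination of 3 with 8 (toluene, 80 °C) should give methyl (E)-3-(4-hydroxy-3-iodo-5-methoxyphenyl)prop-2-enoate F1. Commercial syringaldehyde is acylated (pivaloyl chloride, Et3N, DMAP) to 4-formyl-2,6-dimethoxyphenyl pivalate F2 and reduced (NaBH4, MeOH, 0 °C) to 4-(hydroxymethyl)-2,6-dimethoxyphenyl pivalate F3. Mitsunobu etherification of F1 with F3 (PPh3, DIAD, THF) should give methyl (E)-3-[4-{[3,5-dimethoxy-4-(pivaloyloxy)benzyl]oxy}-3-iodo-5-methoxyphenyl]prop-2-enoate F4. Coupling of the aryl iodide with methyl diazoacetate under Pd(PPh3)4, Ag2CO3 and Et3N, which keeps the diazo group, should give methyl (E)-3-[3-(1-diazo-2-methoxy-2-oxoethyl)-4-{[3,5-dimethoxy-4-(pivaloyloxy)benzyl]oxy}-5-methoxyphenyl]prop-2-enoate F5. Rh2(S-PTTL)4, dirhodium tetrakis[N-phthaloyl-(S)-tert-leucinate], or its antipode, whichever gives 2R, should effect 1,5 insertion of the carbenoid into the benzylic O–CH2 bond and give the cis ester methyl (2R,3S)-2-[3,5-dimethoxy-4-(pivaloyloxy)phenyl]-7-methoxy-5-[(E)-3-methoxy-3-oxoprop-1-enyl]-2,3-dihydro-1-benzofuran-3-carboxylate F6. DBU in warm toluene epimerises C3 (alpha to the ester) while C2 keeps the configuration set by the rhodium catalyst, giving the trans ester methyl (2R,3R)-2-[3,5-dimethoxy-4-(pivaloyloxy)phenyl]-7-methoxy-5-[(E)-3-methoxy-3-oxoprop-1-enyl]-2,3-dihydro-1-benzofuran-3-carboxylate F7. Excess i-Bu2AlH then reduces both methyl esters and cleaves the pivalate to give 11.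

Step 2.
- What may go wrong: thermal or base-induced oligomerisation of the unprotected vinylphenol 2, and sluggish oxidative addition to the electron-rich iodophenoxide with catalyst decay.
- Fallback: the stilbene is made by Suzuki–Miyaura coupling of an alkenylboronate. It sets out from 2 and 3 and comes back at 4. Cross-metathesis of 2 with vinylboronic acid pinacol ester (second-generation Grubbs catalyst (H2IMes)(PCy3)Cl2Ru=CHPh, CH2Cl2, 40 °C) should give 2,6-dimethoxy-4-[(E)-2-(4,4,5,5-tetramethyl-1,3,2-dioxaborolan-2-yl)ethenyl]phenol F8. Coupling of this boronate with 3 (Pd(PPh3)4, K2CO3, dioxane/H2O, 80 °C), a reaction type well established for 5-iodovanillin, should give 4 with the E geometry retained.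

Step 5.
- What may go wrong: hydride opening of the benzylic aryl ether O1–C2 through a quinone methide released from the aluminium phenoxide, or conjugate reduction of the cinnamate.
- Fallback: the ester oxidation level is avoided altogether. It sets out from 7 and comes back at 11. Wittig olefination of 7 with (triphenylphosphoranylidene)acetaldehyde (toluene, 80 °C) should give enal 10, now isolated. Luche reduction (NaBH4, CeCl3·7H2O, MeOH, 0 °C) should give 11 by 1,2-reduction without aluminium reagents.

Further compounds
F1 | step 3 | methyl (E)-3-(4-hydroxy-3-iodo-5-methoxyphenyl)prop-2-enoate | COC(=O)/C=C/c1cc(OC)c(O)c(I)c1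
F2 | step 3 | 4-formyl-2,6-dimethoxyphenyl pivalate | CC(C)(C)C(=O)Oc1c(OC)cc(C=O)cc1OC
F3 | step 3 | 4-(hydroxymethyl)-2,6-dimethoxyphenyl pivalate | CC(C)(C)C(=O)Oc1c(OC)cc(CO)cc1OC
F4 | step 3 | methyl (E)-3-[4-{[3,5-dimethoxy-4-(pivaloyloxy)benzyl]oxy}-3-iodo-5-methoxyphenyl]prop-2-enoate | COC(=O)/C=C/c1cc(OC)c(OCc2cc(OC)c(OC(=O)C(C)(C)C)c(OC)c2)c(I)c1
F5 | step 3 | methyl (E)-3-[3-(1-diazo-2-methoxy-2-oxoethyl)-4-{[3,5-dimethoxy-4-(pivaloyloxy)benzyl]oxy}-5-methoxyphenyl]prop-2-enoate | COC(=O)/C=C/c1cc(OC)c(OCc2cc(OC)c(OC(=O)C(C)(C)C)c(OC)c2)c(C(=[N+]=[N-])C(=O)OC)c1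
F6 | step 3 | methyl (2R,3S)-2-[3,5-dimethoxy-4-(pivaloyloxy)phenyl]-7-methoxy-5-[(E)-3-methoxy-3-oxoprop-1-enyl]-2,3-dihydro-1-benzofuran-3-carboxylate (cis) | COc1cc([C@@H]2Oc3c(OC)cc(/C=C/C(=O)OC)cc3[C@@H]2C(=O)OC)cc(OC)c1OC(=O)C(C)(C)C
F7 | step 3 | methyl (2R,3R)-2-[3,5-dimethoxy-4-(pivaloyloxy)phenyl]-7-methoxy-5-[(E)-3-methoxy-3-oxoprop-1-enyl]-2,3-dihydro-1-benzofuran-3-carboxylate (trans) | COc1cc([C@@H]2Oc3c(OC)cc(/C=C/C(=O)OC)cc3[C@H]2C(=O)OC)cc(OC)c1OC(=O)C(C)(C)C
F8 | step 2 | 2,6-dimethoxy-4-[(E)-2-(4,4,5,5-tetramethyl-1,3,2-dioxaborolan-2-yl)ethenyl]phenol | COc1cc(/C=C/B2OC(C)(C)C(C)(C)O2)cc(OC)c1O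
F0 | step 5 | none | none
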